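**Plan**

- Cuts, last to first: the five O–Si bonds; the aryl C5–Cβ bond of the enone (Heck reaction with an aryl vinyl ketone); the C2–C3 bond of the dihydrofuran (light-driven hydrogen transfer and biradical closure); the central C–C bond of a 1,2-dione (dithiane anion plus aldehyde); the benzyl ether C–O bond (Mitsunobu).
- Enabling feature: C2, a benzylic ether carbon bonded to O1 and to the 4-hydroxyphenyl ring, is joined to C3, a tertiary carbinol that carries an aroyl group. C3 and the aroyl carbon are therefore the two carbonyl carbons of a 1,2-dione on ring A, and O1–C2 is an ortho benzyloxy group whose C–H lies six atoms from the dione oxygen next to ring A.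
- Forward: the ring A aldehyde and the ring B dithiane are joined, the adduct is oxidized and unmasked to the dione, the dihydrofuran ring (the only ring made) closes photochemically, the enone arm is attached at C5, and the silyl groups are removed.
- Stereochemistry: C3 comes from the chiral pybox ligand on scandium, which selects the face of the chelated ketyl. C2 is set relative to C3 in the closing biradical (aryl cis to hydroxyl, anti to aroyl). The E alkene comes from the Heck step.

Key step: step 9

Remark on the chemistry: the (S,S) ligand is assumed to give the (2S,3S) product; the sense of induction cannot be foreseen for this substrate, and the (R,R) ligand would take its place should the sense prove opposite.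

Abbreviations: TBS = tert-butyldimethylsilyl; TBSO = tert-butyldimethylsilyloxy. Compounds 12, 16, 17 and 18 are handled with exclusion of daylight.

**Route**

Step 1
Reactants: 1 4-hydroxybenzaldehyde
Product: 2 4-(TBSO)benzaldehyde
Conditions: TBSCl, imidazole, DMF, 0 °C to rt
Reagents that add atoms: tert-butyldimethylsilyl chloride, CC(C)(C)[Si](C)(C)Cl
Why: Imidazole-promoted silylation of a phenol, which leaves the aldehyde untouched.

Step 2
Reactants: 2 4-(TBSO)benzaldehyde
Product: 3 [4-(TBSO)phenyl]methanol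
Conditions: NaBH4, MeOH/THF, 0 °C, short reaction time
Reagents that add atoms: none
Why: Borohydride reduction of an aryl aldehyde, with brief exposure at 0 °C so that the aryl silyl ether should stay in place.

Step 3
Reactants: 3 [4-(TBSO)phenyl]methanol; 4 5-bromo-2-hydroxybenzaldehyde
Product: 5 5-bromo-2-{[4-(TBSO)phenyl]methoxy}benzaldehyde
Conditions: PPh3, DIAD, THF, 0 °C to rt
Reagents that add atoms: none
Why: Mitsunobu etherification, in which the acidic salicylaldehyde phenol displaces the activated primary benzylic alcohol under neutral conditions that spare the silyl ether and avoid a labile 4-silyloxybenzyl halide.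

Step 4
Reactants: 6 2,4-dihydroxybenzaldehyde
Product: 7 2,4-bis(TBSO)benzaldehyde
Conditions: TBSCl (2.5 equiv), imidazole, DMF, rt
Reagents that add atoms: tert-butyldimethylsilyl chloride, CC(C)(C)[Si](C)(C)Cl
Why: Imidazole-promoted double silylation of the phenols, the hydrogen-bonded ortho hydroxyl reacting more slowly but completely with excess reagent.

Step 5
Reactants: 7 2,4-bis(TBSO)benzaldehyde
Product: 8 2-[2,4-bis(TBSO)phenyl]-1,3-dithiane
Conditions: propane-1,3-dithiol, BF3·OEt2 (cat.), CH2Cl2, 0 °C
Reagents that add atoms: propane-1,3-dithiol, SCCCS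
Why: Lewis-acid-catalysed dithioacetalization of an aryl aldehyde (first stage of the Corey–Seebach sequence), with catalytic acid at 0 °C that aryl silyl ethers should tolerate.

Step 6
Reactants: 8 2-[2,4-bis(TBSO)phenyl]-1,3-dithiane; 5 5-bromo-2-{[4-(TBSO)phenyl]methoxy}benzaldehyde
Product: 10 racemic (5-bromo-2-{[4-(TBSO)phenyl]methoxy}phenyl){2-[2,4-bis(TBSO)phenyl]-1,3-dithian-2-yl}methanol, via 2-lithio-1,3-dithiane 9 (not isolated)
Conditions: n-BuLi (slightly less than 8), THF, −78 to −40 °C; then 5, −78 °C; AcOH, −78 °C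
Reagents that add atoms: none
Why: Corey–Seebach umpolung, in which the sulfur-stabilized carbanion should add to the aldehyde far faster than it exchanges with the aryl bromide, the low temperature should keep the ortho silyl group on oxygen, and the new carbinol centre is racemic and disappears in step 7.

Step 7
Reactants: 10 racemic (5-bromo-2-{[4-(TBSO)phenyl]methoxy}phenyl){2-[2,4-bis(TBSO)phenyl]-1,3-dithian-2-yl}methanol
Product: 11 (5-bromo-2-{[4-(TBSO)phenyl]methoxy}phenyl){2-[2,4-bis(TBSO)phenyl]-1,3-dithian-2-yl}methanone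
Conditions: Dess–Martin periodinane, pyridine, CH2Cl2, 0 °C to rt
Reagents that add atoms: none
Why: Dess–Martin oxidation of a hindered benzylic carbinol under anhydrous buffered conditions, which should leave the dithiane sulfur atoms and the silyl ethers alone.

Step 8
Reactants: 11 (5-bromo-2-{[4-(TBSO)phenyl]methoxy}phenyl){2-[2,4-bis(TBSO)phenyl]-1,3-dithian-2-yl}methanone
Product: 12 1-(5-bromo-2-{[4-(TBSO)phenyl]methoxy}phenyl)-2-[2,4-bis(TBSO)phenyl]ethane-1,2-dione
Conditions: Hg(ClO4)2·3H2O, CaCO3, THF/H2O, 0 °C, dark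
Reagents that add atoms: water, O
Why: Mercury-assisted hydrolysis of a dithioacetal, in which the thionium ion is stabilized by the electron-rich aryl group and CaCO3 takes up the acid so that the silyl ethers and the 4-silyloxybenzyl ether should survive.

Step 9
Reactants: 12 1-(5-bromo-2-{[4-(TBSO)phenyl]methoxy}phenyl)-2-[2,4-bis(TBSO)phenyl]ethane-1,2-dione
Product: 13 [2,4-bis(TBSO)phenyl]{(2S,3S)-5-bromo-3-hydroxy-2-[4-(TBSO)phenyl]-2,3-dihydro-1-benzofuran-3-yl}methanone (hydroxyl cis to the 2-aryl group)
Conditions: Sc(OTf)3 (20 mol %), (S,S)-t-Bu-pybox (24 mol %), 4 Å molecular sieves, CH2Cl2, −40 °C, 450 nm LEDs, argon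
Reagents that add atoms: none
Why: Proposed new method: the 1,2-dione of 12 should chelate Sc(OTf)3 carrying the pybox ligand, which moves its long-wavelength band further into the visible so that at 450 nm mainly the bound, chiral complex is excited; the oxygen of the carbonyl next to ring A then takes a hydrogen from the ortho OCH2Ar group through a seven-membered transition state (1,6-transfer, possibly as electron transfer from the electron-rich benzyl ether followed by proton transfer), and the 1,5-biradical made of a scandium-bound α-keto ketyl and an α-aryloxybenzyl radical collapses to the C2–C3 bond. The closest known reaction type is the Norrish–Yang photocyclization of ortho-benzyloxyphenyl ketones and arylglyoxylates to 3-hydroxy-2-aryl-2,3-dihydrobenzofurans, combined with the known principle that a chiral Lewis acid bound to the chromophore can steer a photoreaction. The dihydrofuran ring closes by radical–radical combination within the 1,5-biradical, a five-membered closure in which the ketyl carbon becomes C3 and the benzylic carbon C2. C3 is controlled by the pybox ligand sphere, which should leave one face of the chelated ketyl open, and C2 by the closing conformer, in which the 4-silyloxyphenyl group turns away from the bulky aroyl–scandium unit and so ends cis to the hydroxyl. The step needs abstraction only at the benzylic CH2 (the silyl ethers offer no C–H next to oxygen and no phenolic proton for excited-state proton transfer), five- over six-membered closure (abstraction by the oxygen on the ring B side would need an eight-membered transition state) and an intact C–Br bond (the long wavelength does not excite it).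

Step 10
Reactants: 7 2,4-bis(TBSO)benzaldehyde; 14 vinylmagnesium bromide
Product: 15 racemic 1-[2,4-bis(TBSO)phenyl]prop-2-en-1-ol
Conditions: THF, −78 °C; sat. aq. NH4Cl at −78 °C
Reagents that add atoms: none
Why: Grignard 1,2-addition to an aryl aldehyde, run and quenched cold so that the magnesium alkoxide should have no time to take over the ortho silyl group.

Step 11
Reactants: 15 racemic 1-[2,4-bis(TBSO)phenyl]prop-2-en-1-ol
Product: 16 1-[2,4-bis(TBSO)phenyl]prop-2-en-1-one
Conditions: activated MnO2 (excess), CH2Cl2, rt, dark; filtered and used at once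
Reagents that add atoms: none
Why: MnO2 oxidation of an alcohol that is both allylic and benzylic, under neutral heterogeneous conditions that suit a polymerization-prone aryl vinyl ketone.

Step 12
Reactants: 13 [2,4-bis(TBSO)phenyl]{(2S,3S)-5-bromo-3-hydroxy-2-[4-(TBSO)phenyl]-2,3-dihydro-1-benzofuran-3-yl}methanone; 16 1-[2,4-bis(TBSO)phenyl]prop-2-en-1-one
Product: 17 (E)-1-[2,4-bis(TBSO)phenyl]-3-{(2S,3S)-3-[2,4-bis(TBSO)benzoyl]-3-hydroxy-2-[4-(TBSO)phenyl]-2,3-dihydro-1-benzofuran-5-yl}prop-2-en-1-one
Conditions: Pd2(dba)3 (2.5 mol %), [HP(t-Bu)3]BF4 (10 mol %), Cy2NMe, 16 (2 equiv), 1,4-dioxane, rt to 40 °C, dark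
Reagents that add atoms: none
Why: Mizoroki–Heck reaction, in which the bulky electron-rich phosphine should allow oxidative addition to the electron-rich aryl bromide near room temperature, syn insertion at the terminal carbon of the enone and syn β-hydride elimination give the E alkene, and C2 and C3 are not touched.

Step 13
Reactants: 17 (E)-1-[2,4-bis(TBSO)phenyl]-3-{(2S,3S)-3-[2,4-bis(TBSO)benzoyl]-3-hydroxy-2-[4-(TBSO)phenyl]-2,3-dihydro-1-benzofuran-5-yl}prop-2-en-1-one
Product: 18 (E)-1-(2,4-dihydroxyphenyl)-3-[(2S,3S)-3-(2,4-dihydroxybenzoyl)-3-hydroxy-2-(4-hydroxyphenyl)-2,3-dihydro-1-benzofuran-5-yl]prop-2-en-1-one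
Conditions: TBAF (6 equiv), AcOH (6 equiv), THF, 0 °C, dark
Reagents that add atoms: none
Why: Fluoride cleavage of five aryl silyl ethers, with AcOH keeping the liberated phenols protonated so that ring opening at C2 through a quinone methide, ketol rearrangement at C3 and closure of the 2'-hydroxychalcone to a flavanone should be avoided and both stereocentres and the E alkene stay as set.

**Compound list**

1 | 4-hydroxybenzaldehyde | O=Cc1ccc(O)cc1 | starting material
2 | 4-(TBSO)benzaldehyde | O=Cc1ccc(O[Si](C)(C)C(C)(C)C)cc1 | intermediate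
3 | [4-(TBSO)phenyl]methanol | OCc1ccc(O[Si](C)(C)C(C)(C)C)cc1 | intermediate
4 | 5-bromo-2-hydroxybenzaldehyde (5-bromosalicylaldehyde) | O=Cc1cc(Br)ccc1O | starting material
5 | 5-bromo-2-{[4-(TBSO)phenyl]methoxy}benzaldehyde | O=Cc1cc(Br)ccc1OCc1ccc(O[Si](C)(C)C(C)(C)C)cc1 | intermediate
6 | 2,4-dihydroxybenzaldehyde | O=Cc1ccc(O)cc1O | starting material
7 | 2,4-bis(TBSO)benzaldehyde | O=Cc1ccc(O[Si](C)(C)C(C)(C)C)cc1O[Si](C)(C)C(C)(C)C | intermediate
8 | 2-[2,4-bis(TBSO)phenyl]-1,3-dithiane | C1(SCCCS1)c1ccc(O[Si](C)(C)C(C)(C)C)cc1O[Si](C)(C)C(C)(C)C | intermediate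
9 | {2-[2,4-bis(TBSO)phenyl]-1,3-dithian-2-yl}lithium | [Li]C1(SCCCS1)c1ccc(O[Si](C)(C)C(C)(C)C)cc1O[Si](C)(C)C(C)(C)C | intermediate
10 | racemic (5-bromo-2-{[4-(TBSO)phenyl]methoxy}phenyl){2-[2,4-bis(TBSO)phenyl]-1,3-dithian-2-yl}methanol | OC(c1cc(Br)ccc1OCc1ccc(O[Si](C)(C)C(C)(C)C)cc1)C1(SCCCS1)c1ccc(O[Si](C)(C)C(C)(C)C)cc1O[Si](C)(C)C(C)(C)C | intermediate
11 | (5-bromo-2-{[4-(TBSO)phenyl]methoxy}phenyl){2-[2,4-bis(TBSO)phenyl]-1,3-dithian-2-yl}methanone | O=C(c1cc(Br)ccc1OCc1ccc(O[Si](C)(C)C(C)(C)C)cc1)C1(SCCCS1)c1ccc(O[Si](C)(C)C(C)(C)C)cc1O[Si](C)(C)C(C)(C)C | intermediate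
12 | 1-(5-bromo-2-{[4-(TBSO)phenyl]methoxy}phenyl)-2-[2,4-bis(TBSO)phenyl]ethane-1,2-dione | O=C(C(=O)c1ccc(O[Si](C)(C)C(C)(C)C)cc1O[Si](C)(C)C(C)(C)C)c1cc(Br)ccc1OCc1ccc(O[Si](C)(C)C(C)(C)C)cc1 | intermediate
13 | [2,4-bis(TBSO)phenyl]{(2S,3S)-5-bromo-3-hydroxy-2-[4-(TBSO)phenyl]-2,3-dihydro-1-benzofuran-3-yl}methanone | Brc1ccc2c(c1)[C@@](O)(C(=O)c1ccc(O[Si](C)(C)C(C)(C)C)cc1O[Si](C)(C)C(C)(C)C)[C@H](c1ccc(O[Si](C)(C)C(C)(C)C)cc1)O2 | intermediate
14 | vinylmagnesium bromide | C=C[Mg]Br | starting material
15 | racemic 1-[2,4-bis(TBSO)phenyl]prop-2-en-1-ol | C=CC(O)c1ccc(O[Si](C)(C)C(C)(C)C)cc1O[Si](C)(C)C(C)(C)C | intermediate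
16 | 1-[2,4-bis(TBSO)phenyl]prop-2-en-1-one | C=CC(=O)c1ccc(O[Si](C)(C)C(C)(C)C)cc1O[Si](C)(C)C(C)(C)C | intermediate
17 | (E)-1-[2,4-bis(TBSO)phenyl]-3-{(2S,3S)-3-[2,4-bis(TBSO)benzoyl]-3-hydroxy-2-[4-(TBSO)phenyl]-2,3-dihydro-1-benzofuran-5-yl}prop-2-en-1-one | O=C(/C=C/c1ccc2c(c1)[C@@](O)(C(=O)c1ccc(O[Si](C)(C)C(C)(C)C)cc1O[Si](C)(C)C(C)(C)C)[C@H](c1ccc(O[Si](C)(C)C(C)(C)C)cc1)O2)c1ccc(O[Si](C)(C)C(C)(C)C)cc1O[Si](C)(C)C(C)(C)C | intermediate
18 | (E)-1-(2,4-dihydroxyphenyl)-3-[(2S,3S)-3-(2,4-dihydroxybenzoyl)-3-hydroxy-2-(4-hydroxyphenyl)-2,3-dihydro-1-benzofuran-5-yl]prop-2-en-1-one (CNP0317806.1) | O=C(/C=C/c1ccc2c(c1)[C@@](O)(C(=O)c1ccc(O)cc1O)[C@H](c1ccc(O)cc1)O2)c1ccc(O)cc1O | target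

**Step count and risks**

Total step count: 13. Longest linear sequence: 9 steps (steps 1, 2, 3, 6, 7, 8, 9, 12, 13).

Steps most likely to fail:

1. Step 9. Tying both carbonyl oxygens to scandium may slow the hydrogen transfer, unbound dione may react in the background and erode enantiomeric purity, and the facial discrimination at the ketyl carbon by the ligand sphere is untested. Fallback with known chemistry, setting out from 12: irradiation without any Lewis acid (420 nm, benzene, rt, argon) is the plain Norrish–Yang photocyclization of the kind known for ortho-benzyloxyphenyl ketones and arylglyoxylates. It should give the cis ketol as a racemate, that is 13 together with its mirror image, the (2R,3R) enantiomer of 13 F1, any trans isomer being removed on silica. Preparative chromatography on a chiral stationary phase (amylose tris(3,5-dimethylphenylcarbamate), supercritical CO2/2-propanol) then separates the two, and the route is rejoined at 13.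

2. Step 6. The ortho silyl group may migrate from oxygen to the carbanion carbon of 9 before addition, or the crowded anion may add slowly and reversibly. Fallback that avoids any carbanion or alkoxide next to ring B, setting out from 5: Colvin homologation (TMSCHN2, LiN(i-Pr)2, THF, −78 °C to rt) should give 4-bromo-2-ethynyl-1-{[4-(TBSO)phenyl]methoxy}benzene F2. Sonogashira coupling (PdCl2(PPh3)2, CuI, Et3N, THF, rt) follows, selective for the iodide, with 1-iodo-2,4-bis(TBSO)benzene F3, itself made from commercial 4-iodobenzene-1,3-diol with TBSCl and imidazole. This should give 4-bromo-2-{[2,4-bis(TBSO)phenyl]ethynyl}-1-{[4-(TBSO)phenyl]methoxy}benzene F4. Buffered permanganate oxidation of the diarylalkyne (KMnO4, NaHCO3, MgSO4, acetone/H2O, rt) leads to the dione, and the route is rejoined at 12; steps 5, 7 and 8 are then not needed.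

3. Step 12. Polymerization of 16 or amine-induced conjugate additions may outrun the slow oxidative addition to the electron-rich aryl bromide. Fallback that forms the alkene by metathesis, setting out from 13: Stille coupling (Pd(PPh3)4, tributyl(vinyl)stannane, toluene, 90 °C) should give [2,4-bis(TBSO)phenyl]{(2S,3S)-5-ethenyl-3-hydroxy-2-[4-(TBSO)phenyl]-2,3-dihydro-1-benzofuran-3-yl}methanone F5. Cross-metathesis of this styrene with 16 under neutral conditions (second-generation Hoveyda–Grubbs catalyst, CH2Cl2, 40 °C) should give the E enone, and the route is rejoined at 17.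

**Further compounds**

F1 | step 9 | (2R,3R) enantiomer of 13, [2,4-bis(TBSO)phenyl]{(2R,3R)-5-bromo-3-hydroxy-2-[4-(TBSO)phenyl]-2,3-dihydro-1-benzofuran-3-yl}methanone | Brc1ccc2c(c1)[C@](O)(C(=O)c1ccc(O[Si](C)(C)C(C)(C)C)cc1O[Si](C)(C)C(C)(C)C)[C@@H](c1ccc(O[Si](C)(C)C(C)(C)C)cc1)O2
F2 | step 6 | 4-bromo-2-ethynyl-1-{[4-(TBSO)phenyl]methoxy}benzene | C#Cc1cc(Br)ccc1OCc1ccc(O[Si](C)(C)C(C)(C)C)cc1
F3 | step 6 | 1-iodo-2,4-bis(TBSO)benzene | Ic1ccc(O[Si](C)(C)C(C)(C)C)cc1O[Si](C)(C)C(C)(C)C
F4 | step 6 | 4-bromo-2-{[2,4-bis(TBSO)phenyl]ethynyl}-1-{[4-(TBSO)phenyl]methoxy}benzene | Brc1ccc(OCc2ccc(O[Si](C)(C)C(C)(C)C)cc2)c(C#Cc2ccc(O[Si](C)(C)C(C)(C)C)cc2O[Si](C)(C)C(C)(C)C)c1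
F5 | step 12 | [2,4-bis(TBSO)phenyl]{(2S,3S)-5-ethenyl-3-hydroxy-2-[4-(TBSO)phenyl]-2,3-dihydro-1-benzofuran-3-yl}methanone | C=Cc1ccc2c(c1)[C@@](O)(C(=O)c1ccc(O[Si](C)(C)C(C)(C)C)cc1O[Si](C)(C)C(C)(C)C)[C@H](c1ccc(O[Si](C)(C)C(C)(C)C)cc1)O2
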